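**Plan**

1. Numbering (eremophilane): ring A = C1, C2, C3, C4, C5, C10; ring B = C5 to C10; C14 = methyl on C5, C15 = methyl on C4, C11 to C13 = isopropylidene on C7. The target is (3R,4R,5R,9S,10R).
2. Retrosynthetic cuts, in order: the ester C–O bond at C3; the C9–O bond; the C3–C4 bond (ring A); the C7=C11 bond; then C5–C6 and C9–C10 together (ring B, Diels–Alder).
3. Forward: ring B arises first from an (E)-2-methyl enal and a 2-silyloxy diene, and its enol ether is spent to place C11–C13 on C7. Ring A is closed last through C3–C4; then the separately made trienoic acid is joined at O3 and C9 is hydroxylated.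
4. Enabling feature: C4 carries the C15 methyl and hangs on the quaternary C5, so a vinyl group on C5 (C4=C15) is a latent "C4 radical plus C15 methyl". A C3 aldehyde on the C10 side chain completes the six atoms C4, C5, C10, C1, C2, C3, and vinyl and chain are trans-diequatorial on ring B. One hydrogen-atom transfer and one 6-exo closure should therefore give ring A, the trans-decalin, the C3 hydroxyl and the C4 methyl at once.
5. Stereochemistry: C5 and C10 from the cycloaddition (absolute sense from the chiral catalyst, relative sense from the E alkene); C3 and C4 from the chair transition state under the axial C14 methyl; C9 from oxygen transfer anti to C14; the alkene geometries of the acid from syn-carboalumination and Heck coupling.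

Key step: step 13

Assumption: the facial sense of the oxazaborolidinium catalyst in step 7 is taken from the formyl C–H···O binding model for α-substituted enals; the antipodal catalyst serves if the sense on this enal is the reverse.

**Route**

Step 1
Reactants: 1 (2E)-oct-2-enal
Product: 2 (3E)-non-3-en-1-yne
Conditions: Me3SiCHN2, n-BuLi, THF, −78 °C; then 1, −78 → 0 °C
Reagents that add atoms: trimethylsilyldiazomethane, C[Si](C)(C)C=[N+]=[N-]
Why: Colvin alkyne synthesis, in which the lithiated diazo reagent adds to the aldehyde, lithium trimethylsilanolate leaves in a Peterson-type elimination and the alkylidene carbene rearranges by 1,2-hydrogen shift to the terminal alkyne without touching the E alkene, whereas the methanolic Ohira–Bestmann variant is avoided because methoxide adds to enals.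

Step 2
Reactants: 2 (3E)-non-3-en-1-yne
Product: 4 (1E,3E)-1-iodo-2-methylnona-1,3-diene, via alkenylalane 3 (not isolated)
Conditions: Me3Al (2 equiv), Cp2ZrCl2 (0.2 equiv), CH2Cl2, 0 °C → rt; then I2, THF, −30 → 0 °C
Reagents that add atoms: trimethylaluminium, C[Al](C)C; iodine, II
Why: Negishi carboalumination, in which Cp2ZrCl2-catalysed syn addition of Me–Al across the terminal alkyne puts the methyl on the internal carbon and aluminium on the terminus, and iodine cleaves the C–Al bond with retention, so the new trisubstituted alkene should be E and no stereocentre is formed.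

Step 3
Reactants: 4 (1E,3E)-1-iodo-2-methylnona-1,3-diene; 5 ethyl prop-2-enoate
Product: 6 ethyl (2E,4E,6E)-5-methyldodeca-2,4,6-trienoate
Conditions: Pd(OAc)2 (5 mol %), K2CO3, n-Bu4NCl, DMF, rt
Reagents that add atoms: none
Why: Heck reaction, in which oxidative addition of the alkenyl iodide to zerovalent palladium with retention, syn insertion of the acrylate and syn β-hydride elimination should give the 2E enoate and leave the 4E and 6E alkenes as they are.

Step 4
Reactants: 6 ethyl (2E,4E,6E)-5-methyldodeca-2,4,6-trienoate
Product: 7 (2E,4E,6E)-5-methyldodeca-2,4,6-trienoic acid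
Conditions: LiOH·H2O, THF/MeOH/H2O (3:1:1), rt; then 1 M HCl to pH 3
Reagents that add atoms: lithium hydroxide, [Li+].[OH-]
Why: Ester saponification, in which hydroxide attacks the unhindered ethyl ester and the conjugated carboxylate is stable to the mild base, so the triene geometry should be kept.

Step 5
Reactants: 8 but-3-en-2-one
Product: 9 (buta-1,3-dien-2-yloxy)tri(propan-2-yl)silane
Conditions: i-Pr3SiOTf, Et3N, Et2O, 0 °C → rt
Reagents that add atoms: triisopropylsilyl trifluoromethanesulfonate, CC(C)[Si](OS(=O)(=O)C(F)(F)F)(C(C)C)C(C)C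
Why: Soft enolisation of the methyl ketone with a silyl triflate and an amine gives the 2-silyloxy diene, and the bulky triisopropylsilyl group is chosen so that the enol ether survives the acidic catalyst of step 7 and chromatography.

Step 6
Reactants: 10 methyl 4-oxobutanoate; 11 2-(triphenylphosphoranylidene)propanal
Product: 12 methyl (4E)-5-methyl-6-oxohex-4-enoate
Conditions: toluene, 80 °C
Reagents that add atoms: none
Why: Wittig reaction of a stabilised ylide with an aliphatic aldehyde is E-selective and places the formyl group trans to the chain, which is what the cycloaddition needs, and no stereocentre is formed.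

Step 7
Reactants: 12 methyl (4E)-5-methyl-6-oxohex-4-enoate; 9 (buta-1,3-dien-2-yloxy)tri(propan-2-yl)silane
Product: 13 methyl 3-[(1S,6S)-6-formyl-6-methyl-3-{[tri(propan-2-yl)silyl]oxy}cyclohex-3-en-1-yl]propanoate
Conditions: (R)-oxazaborolidine from (R)-α,α-diphenylprolinol and 2-methylphenylboronic acid (20 mol %), Tf2NH (18 mol %), CH2Cl2, −78 → −40 °C
Reagents that add atoms: none
Why: Diels–Alder reaction catalysed by a chiral cationic oxazaborolidine, in which the 2-silyloxy diene adds para (its nucleophilic CH2 terminus C9 to the enal β-carbon C10, C6 to C5), suprafacial addition turns the E geometry into the trans relation of formyl (C4) and side chain (so the C14 methyl is cis to the chain), and on the formyl C–H···O binding model the aryl group of the (R)-catalyst covers the Re face of C5 so that the diene should add to its Si face and give the (1S,6S) adduct.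

Step 8
Reactants: 13 methyl 3-[(1S,6S)-6-formyl-6-methyl-3-{[tri(propan-2-yl)silyl]oxy}cyclohex-3-en-1-yl]propanoate
Product: 14 methyl 3-[(1S,6R)-6-ethenyl-6-methyl-3-{[tri(propan-2-yl)silyl]oxy}cyclohex-3-en-1-yl]propanoate
Conditions: Ph3PCH3Br, KOt-Bu, THF, 0 °C
Reagents that add atoms: methyltriphenylphosphonium bromide, C[P+](c1ccccc1)(c1ccccc1)c1ccccc1.[Br-]
Why: Wittig methylenation of the non-enolisable aldehyde turns C4 into the vinyl carbon of C4=C15 while the ester and the hindered enol ether should not react with the unstabilised ylide at 0 °C, and the descriptor at C5 changes only through the priority rules.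

Step 9
Reactants: 14 methyl 3-[(1S,6R)-6-ethenyl-6-methyl-3-{[tri(propan-2-yl)silyl]oxy}cyclohex-3-en-1-yl]propanoate; 15 2,2-dimethoxypropane
Product: 16 methyl 3-[(1S,2R,4RS)-2-ethenyl-4-(2-methoxypropan-2-yl)-2-methyl-5-oxocyclohexyl]propanoate
Conditions: Me3SiOTf (0.2 equiv), CH2Cl2, −78 °C
Reagents that add atoms: none
Why: Mukaiyama-type addition of the enol silane to the oxocarbenium ion generated from the ketal forms the C7–C11 bond regiospecifically, because the cycloaddition left the enol ether double bond between C7 and C8, and the new C7 centre is lost in step 10 and need not be controlled.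

Step 10
Reactants: 16 methyl 3-[(1S,2R,4RS)-2-ethenyl-4-(2-methoxypropan-2-yl)-2-methyl-5-oxocyclohexyl]propanoate
Product: 17 methyl 3-[(1S,2R)-2-ethenyl-2-methyl-5-oxo-4-(propan-2-ylidene)cyclohexyl]propanoate
Conditions: DBU, toluene, 60 °C
Reagents that add atoms: none
Why: E1cB elimination of methanol from the β-methoxy ketone can only give the conjugated tetrasubstituted isopropylidene enone, so no isopropenyl isomer should arise and C5 and C10 are untouched.

Step 11
Reactants: 17 methyl 3-[(1S,2R)-2-ethenyl-2-methyl-5-oxo-4-(propan-2-ylidene)cyclohexyl]propanoate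
Product: 18 3-[(1S,2R,5RS)-2-ethenyl-5-hydroxy-2-methyl-4-(propan-2-ylidene)cyclohexyl]propan-1-ol
Conditions: i-Bu2AlH (4 equiv), CH2Cl2, −78 → 0 °C
Reagents that add atoms: none
Why: Hydride reduction with excess i-Bu2AlH takes the ester to the primary alcohol and, because an ester cannot be reduced in preference to a ketone, also the enone carbonyl (1,2-reduction) to an allylic alcohol whose configuration is irrelevant since it is re-oxidised in step 12.

Step 12
Reactants: 18 3-[(1S,2R,5RS)-2-ethenyl-5-hydroxy-2-methyl-4-(propan-2-ylidene)cyclohexyl]propan-1-ol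
Product: 19 3-[(1S,2R)-2-ethenyl-2-methyl-5-oxo-4-(propan-2-ylidene)cyclohexyl]propanal
Conditions: Dess–Martin periodinane (2.6 equiv), CH2Cl2, 0 °C → rt
Reagents that add atoms: none
Why: Dess–Martin oxidation converts both the primary and the allylic alcohol under near-neutral conditions, which returns the enone and gives the C3 aldehyde without the strong acid or base that could start an aldol reaction of this 1,6-keto aldehyde.

Step 13
Reactants: 19 3-[(1S,2R)-2-ethenyl-2-methyl-5-oxo-4-(propan-2-ylidene)cyclohexyl]propanal
Product: 20 (4aS,5R,6R,8aS)-6-hydroxy-4a,5-dimethyl-3-(propan-2-ylidene)-3,4,4a,5,6,7,8,8a-octahydronaphthalen-2(1H)-one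
Conditions: Fe(acac)3 (0.3 equiv), PhSiH3 (2.5 equiv), degassed EtOH, 50 °C, argon
Reagents that add atoms: none
Why: Proposed new method: the iron hydride formed from Fe(acac)3 and PhSiH3 should transfer a hydrogen atom to the terminal carbon C15 of the vinyl group (the tetrasubstituted, electron-poor C7=C11 alkene is a poor acceptor), creating the C15 methyl and a secondary radical at C4 that adds to the aldehyde carbon C3, after which the alkoxy radical is reduced by divalent iron or by hydrogen transfer; the closest known reactions are the iron-hydride hydrogen-atom-transfer cyclisation of alkene-tethered ketones to tertiary alcohols and the tin-hydride 6-exo cyclisation of alkyl radicals onto aldehydes, so only the aldehyde acceptor under this initiation is new. Ring A closes in the 6-exo-trig mode onto C=O through C4, C5, C10, C1, C2 and C3. At C3 the carbonyl oxygen should lie pseudo-equatorial in the chair transition state fused to ring B, because the pseudo-axial position is syn-axial to the C14 methyl on C5, which gives the 3α (R) alcohol; at C4 the planar radical carbon should carry its methyl pseudo-equatorial, anti to the C5–C10 bond, which gives the 4β (R) methyl, cis to C14 and trans to the hydroxyl. The addition to C=O is reversible by β-scission, which should funnel material toward the all-equatorial alkoxy radical before it is reduced. The step needs ring closure to outrun reduction of the C4 radical and of the aldehyde, which the low stationary concentration of metal hydride and the polarity-matched attack of a nucleophilic alkyl radical on an unhindered aldehyde should secure, and it needs no competing ring size, which holds because attack of C4 on C8 or C11 would require a bridged or a 5-endo closure.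

Step 14
Reactants: 20 (4aS,5R,6R,8aS)-6-hydroxy-4a,5-dimethyl-3-(propan-2-ylidene)-3,4,4a,5,6,7,8,8a-octahydronaphthalen-2(1H)-one; 7 (2E,4E,6E)-5-methyldodeca-2,4,6-trienoic acid
Product: 22 (1R,2R,4aS,8aS)-1,8a-dimethyl-6-oxo-7-(propan-2-ylidene)decahydronaphthalen-2-yl (2E,4E,6E)-5-methyldodeca-2,4,6-trienoate, via mixed anhydride 21 (not isolated)
Conditions: 7, 2,4,6-trichlorobenzoyl chloride, Et3N, THF, rt; then 20, DMAP, toluene, rt
Reagents that add atoms: none
Why: Yamaguchi esterification, in which the acid is activated as the mixed anhydride with the hindered trichlorobenzoyl group and 4-dimethylaminopyridine transfers the trienoyl group to the equatorial C3 hydroxyl with retention at C3 under conditions mild enough for the triene.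

Step 15
Reactants: 22 (1R,2R,4aS,8aS)-1,8a-dimethyl-6-oxo-7-(propan-2-ylidene)decahydronaphthalen-2-yl (2E,4E,6E)-5-methyldodeca-2,4,6-trienoate
Product: 24 (1R,2R,4aR,5S,8aR)-5-hydroxy-1,8a-dimethyl-6-oxo-7-(propan-2-ylidene)decahydronaphthalen-2-yl (2E,4E,6E)-5-methyldodeca-2,4,6-trienoate, via potassium enolate 23 (not isolated)
Conditions: KN(SiMe3)2 (1.1 equiv), THF, −78 °C; then 2-(phenylsulfonyl)-3-phenyloxaziridine, −78 °C; AcOH quench
Reagents that add atoms: 2-(phenylsulfonyl)-3-phenyloxaziridine, O=S(=O)(c1ccccc1)N1OC1c1ccccc1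
Why: Enolate oxidation with an N-sulfonyloxaziridine, in which KN(SiMe3)2 at −78 °C should remove a proton from C9, the only α-position left on the ketone (C7 is blocked by the isopropylidene and the ester has no α-hydrogen), and oxygen is delivered to the α face, anti to the axial C14 methyl that is syn-axial to the β face of C9, giving the equatorial 9α (S) alcohol, which is also the more stable epimer.

**Compound list**

1 | (2E)-oct-2-enal | CCCCC/C=C/C=O | starting material
2 | (3E)-non-3-en-1-yne | CCCCC/C=C/C#C | intermediate
3 | dimethyl[(1E,3E)-2-methylnona-1,3-dien-1-yl]alane | CCCCC/C=C/C(C)=C/[Al](C)C | intermediate (not isolated)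
4 | (1E,3E)-1-iodo-2-methylnona-1,3-diene | CCCCC/C=C/C(C)=C/I | intermediate
5 | ethyl prop-2-enoate (ethyl acrylate) | C=CC(=O)OCC | starting material
6 | ethyl (2E,4E,6E)-5-methyldodeca-2,4,6-trienoate | CCCCC/C=C/C(C)=C/C=C/C(=O)OCC | intermediate
7 | (2E,4E,6E)-5-methyldodeca-2,4,6-trienoic acid | CCCCC/C=C/C(C)=C/C=C/C(=O)O | intermediate
8 | but-3-en-2-one | CC(=O)C=C | starting material
9 | (buta-1,3-dien-2-yloxy)tri(propan-2-yl)silane | C=CC(=C)O[Si](C(C)C)(C(C)C)C(C)C | intermediate
10 | methyl 4-oxobutanoate | COC(=O)CCC=O | starting material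
11 | 2-(triphenylphosphoranylidene)propanal | CC(C=O)=P(c1ccccc1)(c1ccccc1)c1ccccc1 | starting material
12 | methyl (4E)-5-methyl-6-oxohex-4-enoate | COC(=O)CC/C=C(\C)C=O | intermediate
13 | methyl 3-[(1S,6S)-6-formyl-6-methyl-3-{[tri(propan-2-yl)silyl]oxy}cyclohex-3-en-1-yl]propanoate | COC(=O)CC[C@H]1CC(O[Si](C(C)C)(C(C)C)C(C)C)=CC[C@]1(C)C=O | intermediate
14 | methyl 3-[(1S,6R)-6-ethenyl-6-methyl-3-{[tri(propan-2-yl)silyl]oxy}cyclohex-3-en-1-yl]propanoate | COC(=O)CC[C@H]1CC(O[Si](C(C)C)(C(C)C)C(C)C)=CC[C@]1(C)C=C | intermediate
15 | 2,2-dimethoxypropane | COC(C)(C)OC | starting material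
16 | methyl 3-[(1S,2R,4RS)-2-ethenyl-4-(2-methoxypropan-2-yl)-2-methyl-5-oxocyclohexyl]propanoate (C7 epimers) | COC(=O)CC[C@H]1CC(=O)C(C(C)(C)OC)C[C@]1(C)C=C | intermediate
17 | methyl 3-[(1S,2R)-2-ethenyl-2-methyl-5-oxo-4-(propan-2-ylidene)cyclohexyl]propanoate | COC(=O)CC[C@H]1CC(=O)C(=C(C)C)C[C@]1(C)C=C | intermediate
18 | 3-[(1S,2R,5RS)-2-ethenyl-5-hydroxy-2-methyl-4-(propan-2-ylidene)cyclohexyl]propan-1-ol (C8 epimers) | OCCC[C@H]1CC(O)C(=C(C)C)C[C@]1(C)C=C | intermediate
19 | 3-[(1S,2R)-2-ethenyl-2-methyl-5-oxo-4-(propan-2-ylidene)cyclohexyl]propanal | O=CCC[C@H]1CC(=O)C(=C(C)C)C[C@]1(C)C=C | intermediate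
20 | (4aS,5R,6R,8aS)-6-hydroxy-4a,5-dimethyl-3-(propan-2-ylidene)-3,4,4a,5,6,7,8,8a-octahydronaphthalen-2(1H)-one | O[C@@H]1CC[C@H]2CC(=O)C(=C(C)C)C[C@]2(C)[C@H]1C | intermediate
21 | (2E,4E,6E)-5-methyldodeca-2,4,6-trienoic 2,4,6-trichlorobenzoic anhydride | CCCCC/C=C/C(C)=C/C=C/C(=O)OC(=O)c1c(Cl)cc(Cl)cc1Cl | intermediate (not isolated)
22 | (1R,2R,4aS,8aS)-1,8a-dimethyl-6-oxo-7-(propan-2-ylidene)decahydronaphthalen-2-yl (2E,4E,6E)-5-methyldodeca-2,4,6-trienoate | CCCCC/C=C/C(C)=C/C=C/C(=O)O[C@@H]1CC[C@H]2CC(=O)C(=C(C)C)C[C@]2(C)[C@H]1C | intermediate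
23 | potassium enolate of 22 (C8–O−, C8=C9 double bond) | CCCCC/C=C/C(C)=C/C=C/C(=O)O[C@@H]1CC[C@H]2C=C([O-])C(=C(C)C)C[C@]2(C)[C@H]1C.[K+] | intermediate (not isolated)
24 | (1R,2R,4aR,5S,8aR)-5-hydroxy-1,8a-dimethyl-6-oxo-7-(propan-2-ylidene)decahydronaphthalen-2-yl (2E,4E,6E)-5-methyldodeca-2,4,6-trienoate | CCCCC/C=C/C(C)=C/C=C/C(=O)O[C@@H]1CC[C@H]2[C@H](O)C(=O)C(=C(C)C)C[C@]2(C)[C@H]1C | target

**Count**

Total steps: 15 (4 for acid 7, 1 for diene 9, 10 in the main line).
Longest linear sequence: 10 steps (steps 6 to 15, from 10 to 24).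

**Steps most likely to fail**

Step 13. The C4 radical may be reduced to an ethyl group, or the aldehyde hydrosilylated, before the ring closes, and the planar C4 radical may close with poor facial control. The fallback uses known chemistry, sets out from 14 and comes back at 22. Reduction of the ester of 14 with i-Bu2AlH (1.05 equiv, toluene, −78 °C) should give the aldehyde 3-[(1S,6R)-6-ethenyl-6-methyl-3-{[tri(propan-2-yl)silyl]oxy}cyclohex-3-en-1-yl]propanal F1, the enol ether being inert since no ketone is present at this stage. SmI2 with HMPA and t-BuOH in THF then generates the C3 ketyl from divalent samarium, which closes C3–C4 by ketyl–olefin 6-exo cyclisation onto the vinyl group; the C15 radical is reduced and protonated. The expected product is the alcohol (1R,2R,4aS,8aS)-1,8a-dimethyl-6-{[tri(propan-2-yl)silyl]oxy}-1,2,3,4,4a,5,8,8a-octahydronaphthalen-2-ol F2, the enol ether being untouched by the reagent. Esterification with 7 under the conditions of step 14 gives the trienoate of F2, F3. Addition to 15 as in step 9 gives the β-methoxy ketone F4, and DBU as in step 10 returns 22.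

Step 7. The trisubstituted enal may react too slowly at the low temperature at which the catalyst tells the faces apart, a proton-catalysed background reaction may erode the enantiomeric purity, and the diene may be protodesilylated. The fallback sets out from 12 and 9 and comes back at 13. Cycloaddition promoted by EtAlCl2 (CH2Cl2, −78 °C) should give 13 as the racemate, that is together with its mirror image methyl 3-[(1R,6R)-6-formyl-6-methyl-3-{[tri(propan-2-yl)silyl]oxy}cyclohex-3-en-1-yl]propanoate F5. F5 is removed by preparative chromatography on a chiral stationary phase with supercritical CO2, so that absolute configuration comes from resolution and not from catalysis.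

Step 15. The base may deprotonate the trienoate at its vinylogous positions or add to it, and oxygen transfer may show incomplete facial selectivity. The fallback sets out from 22 and comes back at 24. Soft enolisation with t-BuMe2SiOTf and Et3N (CH2Cl2, 0 °C) should give the tert-butyldimethylsilyl dienol ether of 22, F6, without any strong base. Dimethyldioxirane (acetone, −40 °C) should epoxidise the electron-rich C8=C9 bond from the α face, in a Rubottom-type oxidation, to the 8α,9α-silyloxy oxirane F7. HF·pyridine then opens the oxirane with loss of the silyl group to give 24.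

**Further compounds**

F1 | step 13 | 3-[(1S,6R)-6-ethenyl-6-methyl-3-{[tri(propan-2-yl)silyl]oxy}cyclohex-3-en-1-yl]propanal | O=CCC[C@H]1CC(O[Si](C(C)C)(C(C)C)C(C)C)=CC[C@]1(C)C=C
F2 | step 13 | (1R,2R,4aS,8aS)-1,8a-dimethyl-6-{[tri(propan-2-yl)silyl]oxy}-1,2,3,4,4a,5,8,8a-octahydronaphthalen-2-ol | O[C@@H]1CC[C@H]2CC(O[Si](C(C)C)(C(C)C)C(C)C)=CC[C@]2(C)[C@H]1C
F3 | step 13 | (1R,2R,4aS,8aS)-1,8a-dimethyl-6-{[tri(propan-2-yl)silyl]oxy}-1,2,3,4,4a,5,8,8a-octahydronaphthalen-2-yl (2E,4E,6E)-5-methyldodeca-2,4,6-trienoate | CCCCC/C=C/C(C)=C/C=C/C(=O)O[C@@H]1CC[C@H]2CC(O[Si](C(C)C)(C(C)C)C(C)C)=CC[C@]2(C)[C@H]1C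
F4 | step 13 | (1R,2R,4aS,7RS,8aS)-7-(2-methoxypropan-2-yl)-1,8a-dimethyl-6-oxodecahydronaphthalen-2-yl (2E,4E,6E)-5-methyldodeca-2,4,6-trienoate | CCCCC/C=C/C(C)=C/C=C/C(=O)O[C@@H]1CC[C@H]2CC(=O)C(C(C)(C)OC)C[C@]2(C)[C@H]1C
F5 | step 7 | methyl 3-[(1R,6R)-6-formyl-6-methyl-3-{[tri(propan-2-yl)silyl]oxy}cyclohex-3-en-1-yl]propanoate | COC(=O)CC[C@@H]1CC(O[Si](C(C)C)(C(C)C)C(C)C)=CC[C@@]1(C)C=O
F6 | step 15 | tert-butyldimethylsilyl dienol ether of 22 (silyloxy group on C8, C8=C9 double bond) | CCCCC/C=C/C(C)=C/C=C/C(=O)O[C@@H]1CC[C@H]2C=C(O[Si](C)(C)C(C)(C)C)C(=C(C)C)C[C@]2(C)[C@H]1C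
F7 | step 15 | 8α,9α-epoxide of F6 (oxirane oxygen on the α face of C8 and C9, silyloxy group on C8) | CCCCC/C=C/C(C)=C/C=C/C(=O)O[C@@H]1CC[C@H]2[C@@H]3O[C@]3(O[Si](C)(C)C(C)(C)C)C(=C(C)C)C[C@]2(C)[C@H]1C
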